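Compound numbers are fixed by the route below (1–15). Flavone numbering (O1, C2, C3, C4, C4a, C5–C8, C8a; ring B primed) is used for the atoms of every intermediate.

## The problem

The target 15 is an achiral, fully aromatic flavone: a chromen-4-one (rings A and C) carrying a 2,3,4-trimethoxyphenyl ring B at C2. It has no stereocenter, so the difficulty lies in placing seven oxygen substituents and in telling two free hydroxyls from five methyl ethers. Ring A is substituted everywhere except C6, with hydroxyls at C5 and C8 and a methoxy group at C7. The C5/C8 pair is a para-hydroquinone that is easily oxidized to the 5,8-quinone, above all in base and air, so it should be completed last and handled under acidic or reducing conditions. The two hydroxyls are chemically distinct from the ethers: O5 lies peri to the C4 carbonyl and can be reached by chelation, and C8 is para to O5 and can be reached through the phenolate. The three contiguous methoxy groups of ring B are crowded and sensitive to Lewis acids, which limits how hard a demethylation may be pushed, and the 3-methoxy group is best carried in as an α-methoxy ketone. The feature that makes the key step possible is that O1 is bonded to C8a of ring A and C8a is ortho to C4a, which carries the C4 carbonyl. Ring A can therefore enter as an ortho-bromoaroyl unit, with O1 supplied by the enol oxygen of the ring B carbonyl.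

## Retrosynthesis

**C8–O8 (15 to 13).** The last bond cut is C8–O8, leading back to the 5-hydroxyflavone 13. The hydroquinone is then absent from every intermediate but the last. The substrate itself directs the oxygen: C8 is para to the 5-phenolate, the position attacked in the Elbs persulfate oxidation, and the aryl sulfate 14 masks the new oxygen until acidic hydrolysis. Carrying O8 through the synthesis instead would need a penta-substituted ring A building block with O5 and O8 differentiated from O7. The forward reaction must hydroxylate C8 and not C6; incomplete conversion is tolerable because 13 can be recovered.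

**O5–CH3 (13 to 11).** Compound 13 is traced to the hexamethyl ether 11. Of the six methoxy groups of 11, only the one at C5 forms a six-membered chelate with the C4 carbonyl and a boron Lewis acid (chelate 12), so the methyl ether serves as the protecting group and no special group on O5 is needed. This keeps ring A symmetrical in its precursor. The forward step must remove one methyl group and no more.

**O1–C8a (11 to 10).** This is the strategic cut and leads to the 1-(2-bromoaryl)-2-methoxy-1,3-diketone 10. The neighbouring cut, O1–C2, would require ring A as a phloroglucinol with three differently substituted oxygens. With O1–C8a, bromine marks the position of O1, no phenol has to be protected, and ring A comes from a symmetrical 3,5-dimethoxy bromoarene. Ring C and the complete flavone skeleton, with the 3-methoxy group and ring B in place, arise in one step at the correct oxidation level. The forward reaction needs O-arylation by the ring B enol oxygen only.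

**C3–C4 (10 to 4 and 7, through 9).** The diketone is opened to the α-methoxy ketone 4 and the aldehyde 7, joined as the aldol 9 through the lithium enolate 8 and then oxidized. This cut is preferred over an acylation at the same bond because 7 is one step from a bulk bromoarene, 4 has a single enolizable position, and the aldehyde cannot enolize. The stereocenters of 9 are irrelevant since both become sp2 carbons.

**C4–C4a and C2–C1' (7 to 5; 4 to 1 and 2).** Aldehyde 7 comes from 1-bromo-3,5-dimethoxybenzene 5 by formylation through the iminium salt 6. Ketone 4 comes from 1,2,3-trimethoxybenzene 1 by ortho-lithiation to 3 and acylation with the Weinreb amide 2. Both reactions have one favoured site on a symmetrical arene, and all three starting materials (1, 2, 5) are purchasable.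

## Roads not taken

**Alternative 1:** Aryne insertion, cutting O1–C8a and C4–C4a together.
- Forward step: 3,5-dimethoxybenzyne A3, released by CsF from 3,5-dimethoxy-2-(trimethylsilyl)phenyl trifluoromethanesulfonate A4, would insert into the acyl C–O bond of (Z)-2-methoxy-3-(2,3,4-trimethoxyphenyl)acrylic acid A2. The product is the 2'-hydroxy-α-methoxychalcone A1, (Z)-1-(2-hydroxy-4,6-dimethoxyphenyl)-2-methoxy-3-(2,3,4-trimethoxyphenyl)prop-2-en-1-one. An oxidative cyclization (for example I2 in DMSO) would then give flavone 11, and the end game would be the same as here.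
- Merits: two bonds form in one metal-free step near room temperature. The regiochemistry is right, because the carboxylate oxygen should add to the aryne carbon remote from the 3-methoxy group.
- Weak points: A4 needs several steps from 3,5-dimethoxyphenol and A2 needs two from 2,3,4-trimethoxybenzaldehyde. Simple O-arylation of the carboxylate competes with insertion. A1 can close to the flavanone under the basic fluoride conditions, so a mixture of oxidation levels is likely. Ring C still has to be closed and dehydrogenated.
- Comparison: the aryne road is milder than a copper coupling at 110 °C. The chosen plan offers purchasable ring A and ring B pieces, ring closure and final oxidation level in one step, and about two to three fewer steps to 11. Neither plan has an advantage in the end game.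

**Alternative 2:** Diels–Alder benzannulation, cutting C5–C4a and C8–C8a and building ring A onto a finished pyranone.
- Forward step: 3-methoxy-5-(phenylsulfinyl)-2-(2,3,4-trimethoxyphenyl)-4H-pyran-4-one A6 would react with the diene [4-(benzyloxy)-1,3-dimethoxybuta-1,3-dien-1-yl]oxy(trimethyl)silane A7. Loss of benzenesulfenic acid and of the ketene acetal substituents would aromatize the adduct to 8-(benzyloxy)-5-hydroxy-3,7-dimethoxy-2-(2,3,4-trimethoxyphenyl)-4H-chromen-4-one A5. Hydrogenolysis would then give 15.
- Merits: this is the only road that delivers the three ring A oxygens already differentiated (5-OH free, 7-OMe, 8-OBn). It needs no Elbs oxidation and no selective demethylation, and in that respect it is clearly better than the chosen plan. The polarity also fits, since the benzyloxy-bearing terminus of A7 is the nucleophilic end and should bond to C8a, the β-carbon of the enone.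
- Weak points: both partners are multi-step. A7 is a tetra-oxygenated, hydrolytically fragile diene. A6 needs a 2-aryl-3-methoxypyranone with sulfur at C5, for which no short preparation is evident. The sulfoxide may eliminate before cycloaddition. The total length would be roughly double.
- Comparison: the chosen plan reaches the whole skeleton in five standard steps from three purchasable compounds. Its end game is less elegant but is the classical one for this substitution pattern, and unreacted 13 can be recycled.

**Alternative 3:** Carbonylative α-arylation, cutting C4a–C4 and C4–C3.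
- Forward step: 2-iodo-1,5-dimethoxy-3-(methoxymethoxy)benzene A9, CO and the enolate of ketone 4 would couple under Pd(dba)2 (zerovalent palladium) and a bisphosphine. The product is 1-[2,4-dimethoxy-6-(methoxymethoxy)phenyl]-2-methoxy-3-(2,3,4-trimethoxyphenyl)propane-1,3-dione A8. Acid would remove the acetal and close ring C by cyclodehydration (O1–C2) to flavone 11.
- Merits: it shares 4 and 11 with the chosen plan and replaces aldol plus oxidation by one step. Its ring closure is more certain than any cross-coupling, and the step count to 11 is the same (five). In these respects it is as good or better.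
- Weak points: the coupling must work on an aryl iodide flanked by two ortho oxygen substituents and deactivated by three donors, with an α-alkoxy ketone enolate. Direct α-arylation without CO, O-acylation, and consumption of base by the more acidic product all compete. CO handling is required, and ring A needs a protecting group and a directed iodination.
- Comparison: the chosen plan makes the same C–C bond by an aldol/oxidation pair with no such selectivity demands and uses an unprotected ring A piece that is one step from a bulk chemical. The diketone of Alternative 3 remains reachable by aldol and oxidation if the copper step fails (see the fallback for step 5).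

Key step: step 5

Remark on the chemistry: compounds 1, 2 and 5 are taken as purchasable; enolate 8 is drawn as the chelated Z isomer and iminium salt 6 as its chloride, and neither choice affects the outcome.

## Route

Step 1
Reactants: 1 1,2,3-trimethoxybenzene; 2 N,2-dimethoxy-N-methylacetamide
Product: 4 2-methoxy-1-(2,3,4-trimethoxyphenyl)ethan-1-one, via 2,3,4-trimethoxyphenyllithium 3 (not isolated)
Conditions: n-BuLi, TMEDA, THF, 0 °C to rt; then 2, −78 to 0 °C; 1 M HCl
Reagents that add atoms: none
Why: Directed ortho-metalation, since the only positions ortho to a methoxy group are the two equivalent ones next to the outer ethers, so a single aryllithium 3 forms. Acylation by the Weinreb amide 2 stops at the ketone stage because no second addition occurs before the acidic quench, and this avoids the decarbonylation and ortho-demethylation that threaten a Friedel–Crafts acylation with the corresponding acid chloride.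

Step 2
Reactants: 5 1-bromo-3,5-dimethoxybenzene
Product: 7 2-bromo-4,6-dimethoxybenzaldehyde, via N-(2-bromo-4,6-dimethoxybenzylidene)-N-methylmethanaminium chloride 6 (not isolated)
Conditions: POCl3, DMF, 0 °C then 90 °C; ice–water
Reagents that add atoms: N,N-dimethylformamide, CN(C)C=O; water, O
Why: Vilsmeier–Haack formylation, in which the chloroiminium ion attacks para to one methoxy group and ortho to the other (two equivalent sites next to bromine) in preference to the crowded site between the two methoxy groups, and hydrolysis of 6 releases the aldehyde. Bromine thereby ends up ortho to the future C4 carbonyl with methoxy groups at the future C5 and C7; any isomeric aldehyde should be removable by crystallization.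

Step 3
Reactants: 4 2-methoxy-1-(2,3,4-trimethoxyphenyl)ethan-1-one; 7 2-bromo-4,6-dimethoxybenzaldehyde
Product: 9 3-(2-bromo-4,6-dimethoxyphenyl)-3-hydroxy-2-methoxy-1-(2,3,4-trimethoxyphenyl)propan-1-one (racemic syn/anti mixture), via lithium (Z)-2-methoxy-1-(2,3,4-trimethoxyphenyl)ethen-1-olate 8 (not isolated)
Conditions: LiN(i-Pr)2, THF, −78 °C; then 7, −78 °C; AcOH, −78 °C
Reagents that add atoms: none
Why: Aldol addition of a preformed lithium enolate to a non-enolizable aldehyde; ketone 4 has one acidic position, so enolate 8 forms cleanly, and the cold acetic acid quench prevents retro-aldol cleavage. The two new stereocenters (C3 and C4) form without control as racemic syn and anti isomers, which does not matter because C4 becomes a carbonyl in step 4 and C3 becomes sp2 in step 5.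

Step 4
Reactants: 9 3-(2-bromo-4,6-dimethoxyphenyl)-3-hydroxy-2-methoxy-1-(2,3,4-trimethoxyphenyl)propan-1-one
Product: 10 1-(2-bromo-4,6-dimethoxyphenyl)-2-methoxy-3-(2,3,4-trimethoxyphenyl)propane-1,3-dione (racemic)
Conditions: Dess–Martin periodinane, CH2Cl2, 0 °C to rt
Reagents that add atoms: none
Why: Dess–Martin oxidation of a β-hydroxy ketone to the 1,3-diketone under near-neutral conditions, which avoids the retro-aldol and elimination pathways of basic or strongly acidic oxidants. Both diastereomers of 9 converge on one diketone whose remaining stereocenter at C3 is racemic and labile.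

Step 5
Reactants: 10 1-(2-bromo-4,6-dimethoxyphenyl)-2-methoxy-3-(2,3,4-trimethoxyphenyl)propane-1,3-dione
Product: 11 3,5,7-trimethoxy-2-(2,3,4-trimethoxyphenyl)-4H-chromen-4-one
Conditions: CuI (10 mol %), 1,10-phenanthroline (20 mol %), K2CO3, 4 Å MS, DMF, 110 °C, Ar
Reagents that add atoms: none
Why: K2CO3 removes the proton at C3 of 10, the only acidic C–H, and the diketonate binds monovalent copper in its U-shaped chelating form, in which the oxygen on the ring B carbonyl lies cis to the ring A aroyl group. Copper then inserts into the C8a–Br bond, which the ortho carbonyl activates, to give an aryl–copper enolate (formally trivalent copper) in a seven-membered metallacycle, and C–O reductive elimination forms O1–C8a and regenerates monovalent copper. The closest known reaction type is the CuI-catalyzed intramolecular Ullmann O-arylation of 1-(2-haloaryl)-1,3-diketones to flavones and 2-substituted chromones, and the methoxy group at C3 is a spectator. Ring C closes in the 6-exo-trig sense at an aromatic carbon, the C–Br bond lying outside the new ring, and the conjugated 4-pyranone forms directly at the right oxidation level. No stereocenter is created, and the racemic center at C3 of 10 becomes sp2. The selectivity needed is between the two enolate oxygens and between O- and C-arylation, and geometry secures it: the ring A carbonyl oxygen and C3 could reach C8a only through four-membered rings, so the ring B oxygen is the sole competent nucleophile. Anhydrous base, molecular sieves and exclusion of air are specified because the main competing processes are retro-Claisen cleavage of the diketone by hydroxide and reductive loss of bromine.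

Step 6
Reactants: 11 3,5,7-trimethoxy-2-(2,3,4-trimethoxyphenyl)-4H-chromen-4-one
Product: 13 5-hydroxy-3,7-dimethoxy-2-(2,3,4-trimethoxyphenyl)-4H-chromen-4-one, via 5-[(dichloroboranyl)oxy]-3,7-dimethoxy-2-(2,3,4-trimethoxyphenyl)-4H-chromen-4-one 12 (not isolated)
Conditions: BCl3 (1.5 equiv), CH2Cl2, −78 to 0 °C; then H2O
Reagents that add atoms: none
Why: Chelation-controlled Lewis acid ether cleavage, in which BCl3 binds the C4 carbonyl and the peri 5-methoxy oxygen in a six-membered chelate, chloride removes that methyl group as chloromethane to give 12, and water releases the phenol. Low temperature and a small excess of BCl3 should spare the 3-methoxy group (five-membered chelate only) and the non-chelating ethers at C7 and on ring B; selective 5-demethylation of polymethoxyflavones with BCl3 is standard practice.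

Step 7
Reactants: 13 5-hydroxy-3,7-dimethoxy-2-(2,3,4-trimethoxyphenyl)-4H-chromen-4-one
Product: 15 5,8-dihydroxy-3,7-dimethoxy-2-(2,3,4-trimethoxyphenyl)-4H-chromen-4-one (5,8-dihydroxy-3,7,2',3',4'-pentamethoxyflavone; target), via potassium 5-hydroxy-3,7-dimethoxy-4-oxo-2-(2,3,4-trimethoxyphenyl)-4H-chromen-8-yl sulfate 14 (not isolated)
Conditions: K2S2O8, aq KOH, pyridine, 0 °C to rt, N2; acidify to pH 4–5, extract unreacted 13; then HCl, Na2SO3, H2O, 85 °C
Reagents that add atoms: potassium peroxydisulfate K2S2O8, [K+].[K+].[O-]S(=O)(=O)OOS(=O)(=O)[O-]
Why: Elbs persulfate oxidation, in which the 5-phenolate attacks a peroxide oxygen of peroxydisulfate through its para carbon C8 to give the aryl sulfate 14, which is stable to alkali and air, and hot dilute acid with sulfite then cleaves the S–O bond to release the 8-hydroxyl. Para attack is the normal regiochemistry, and conversion of 5-hydroxy-7-methoxyflavones into their 5,8-dihydroxy congeners is a classical use of the reaction; unreacted 13 is extracted before hydrolysis and recycled.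

## Compound list

1 | 1,2,3-trimethoxybenzene | COc1cccc(OC)c1OC | starting material
2 | N,2-dimethoxy-N-methylacetamide | COCC(=O)N(C)OC | starting material
3 | 2,3,4-trimethoxyphenyllithium | [Li]c1ccc(OC)c(OC)c1OC | intermediate (not isolated)
4 | 2-methoxy-1-(2,3,4-trimethoxyphenyl)ethan-1-one | COCC(=O)c1ccc(OC)c(OC)c1OC | intermediate
5 | 1-bromo-3,5-dimethoxybenzene | COc1cc(Br)cc(OC)c1 | starting material
6 | N-(2-bromo-4,6-dimethoxybenzylidene)-N-methylmethanaminium chloride | COc1cc(Br)c(C=[N+](C)C)c(OC)c1.[Cl-] | intermediate (not isolated)
7 | 2-bromo-4,6-dimethoxybenzaldehyde | COc1cc(Br)c(C=O)c(OC)c1 | intermediate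
8 | lithium (Z)-2-methoxy-1-(2,3,4-trimethoxyphenyl)ethen-1-olate | [Li+].[O-]/C(=C\OC)c1ccc(OC)c(OC)c1OC | intermediate (not isolated)
9 | 3-(2-bromo-4,6-dimethoxyphenyl)-3-hydroxy-2-methoxy-1-(2,3,4-trimethoxyphenyl)propan-1-one, racemic mixture of syn and anti diastereomers | COc1cc(Br)c(C(O)C(OC)C(=O)c2ccc(OC)c(OC)c2OC)c(OC)c1 | intermediate
10 | 1-(2-bromo-4,6-dimethoxyphenyl)-2-methoxy-3-(2,3,4-trimethoxyphenyl)propane-1,3-dione, racemic | COc1cc(Br)c(C(=O)C(OC)C(=O)c2ccc(OC)c(OC)c2OC)c(OC)c1 | intermediate
11 | 3,5,7-trimethoxy-2-(2,3,4-trimethoxyphenyl)-4H-chromen-4-one | COc1cc(OC)c2c(=O)c(OC)c(-c3ccc(OC)c(OC)c3OC)oc2c1 | intermediate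
12 | 5-[(dichloroboranyl)oxy]-3,7-dimethoxy-2-(2,3,4-trimethoxyphenyl)-4H-chromen-4-one | COc1cc(OB(Cl)Cl)c2c(=O)c(OC)c(-c3ccc(OC)c(OC)c3OC)oc2c1 | intermediate (not isolated)
13 | 5-hydroxy-3,7-dimethoxy-2-(2,3,4-trimethoxyphenyl)-4H-chromen-4-one | COc1cc(O)c2c(=O)c(OC)c(-c3ccc(OC)c(OC)c3OC)oc2c1 | intermediate
14 | potassium 5-hydroxy-3,7-dimethoxy-4-oxo-2-(2,3,4-trimethoxyphenyl)-4H-chromen-8-yl sulfate | COc1ccc(-c2oc3c(OS(=O)(=O)[O-])c(OC)cc(O)c3c(=O)c2OC)c(OC)c1OC.[K+] | intermediate (not isolated)
15 | 5,8-dihydroxy-3,7-dimethoxy-2-(2,3,4-trimethoxyphenyl)-4H-chromen-4-one | COc1ccc(-c2oc3c(O)c(OC)cc(O)c3c(=O)c2OC)c(OC)c1OC | target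

## Step count and risks

Total step count: 7. Longest linear sequence: 6 steps (steps 2 to 7, from 5 to 15); step 1 (1 to 4) is the only branch and joins at step 3.

**Step 5 (key step).** Insertion of copper into the C8a–Br bond may be slow, because the arene is electron-rich and the bromide is flanked by the twisted aroyl group. Retro-Claisen cleavage of the diketone by traces of hydroxide, or reductive loss of bromine, could then outpace ring closure. The fallback closes ring C from the other side by acid cyclodehydration (O1–C2). It sets out from ketone 4 and returns at flavone 11.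
- Purchased 2-hydroxy-4,6-dimethoxybenzaldehyde F1 would be protected with MOMCl and i-Pr2NEt as 2,4-dimethoxy-6-(methoxymethoxy)benzaldehyde F2.
- Addition of enolate 8, as in step 3, would give 3-[2,4-dimethoxy-6-(methoxymethoxy)phenyl]-3-hydroxy-2-methoxy-1-(2,3,4-trimethoxyphenyl)propan-1-one F3.
- Dess–Martin oxidation would give 1-[2,4-dimethoxy-6-(methoxymethoxy)phenyl]-2-methoxy-3-(2,3,4-trimethoxyphenyl)propane-1,3-dione F4 (the same diketone that Alternative 3 would reach as A8).
- HCl in methanol would remove the acetal and dehydrate the resulting hydroxy diketone to 11.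

**Step 7.** Conversion may be incomplete, since the chelated 5-phenolate is a weak nucleophile and persulfate is consumed by side oxidation in alkali. The liberated hydroquinone may also be oxidized to the quinone during hydrolysis and isolation. The fallback goes through the quinone deliberately. It sets out from 13 and returns at 15. Oxidation of 13 with (KSO3)2NO (Fremy's salt) in buffered aqueous acetone would give 3,7-dimethoxy-2-(2,3,4-trimethoxyphenyl)-4H-chromene-4,5,8-trione F5. Two-phase reduction with Na2S2O4 would then give 15.

**Step 6.** A second methyl group may be lost, either the 3-methoxy group through its five-membered chelate or an ether of the crowded ring B, if BCl3 is in excess or the mixture warms. The fallback moves the demethylation to the aldehyde stage, where only one ether can chelate. It sets out from aldehyde 7 and returns at 13.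
- BCl3 would convert 7 into 2-bromo-6-hydroxy-4-methoxybenzaldehyde F6.
- Benzyl bromide and K2CO3 would give 2-(benzyloxy)-6-bromo-4-methoxybenzaldehyde F7.
- Addition of enolate 8 would give 3-[2-(benzyloxy)-6-bromo-4-methoxyphenyl]-3-hydroxy-2-methoxy-1-(2,3,4-trimethoxyphenyl)propan-1-one F8.
- Dess–Martin oxidation would give 1-[2-(benzyloxy)-6-bromo-4-methoxyphenyl]-2-methoxy-3-(2,3,4-trimethoxyphenyl)propane-1,3-dione F9.
- The conditions of step 5 would close it to 5-(benzyloxy)-3,7-dimethoxy-2-(2,3,4-trimethoxyphenyl)-4H-chromen-4-one F10.
- Hydrogenolysis (H2, 10% Pd/C, EtOAc) would release 13 without touching any methyl ether.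

**Step 3.** The aldol addition may reverse, since the aldehyde is electron-rich and flanked by two ortho substituents, and proton transfer may erode conversion. The fallback makes the C3–C4 bond by acylation and skips the oxidation. It sets out from 7 and returns at diketone 10. Pinnick oxidation (NaClO2, NaH2PO4, 2-methyl-2-butene) would give 2-bromo-4,6-dimethoxybenzoic acid F11. Oxalyl chloride with catalytic DMF would give 2-bromo-4,6-dimethoxybenzoyl chloride F12. This would C-acylate ketone 4 under soft enolization (MgBr2·OEt2, i-Pr2NEt, CH2Cl2) to give 10.

## Further compounds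

F1 | step 5 | 2-hydroxy-4,6-dimethoxybenzaldehyde | COc1cc(O)c(C=O)c(OC)c1
F2 | step 5 | 2,4-dimethoxy-6-(methoxymethoxy)benzaldehyde | COCOc1cc(OC)cc(OC)c1C=O
F3 | step 5 | 3-[2,4-dimethoxy-6-(methoxymethoxy)phenyl]-3-hydroxy-2-methoxy-1-(2,3,4-trimethoxyphenyl)propan-1-one, racemic mixture of syn and anti diastereomers | COCOc1cc(OC)cc(OC)c1C(O)C(OC)C(=O)c1ccc(OC)c(OC)c1OC
F4 | step 5 | 1-[2,4-dimethoxy-6-(methoxymethoxy)phenyl]-2-methoxy-3-(2,3,4-trimethoxyphenyl)propane-1,3-dione, racemic | COCOc1cc(OC)cc(OC)c1C(=O)C(OC)C(=O)c1ccc(OC)c(OC)c1OC
F5 | step 7 | 3,7-dimethoxy-2-(2,3,4-trimethoxyphenyl)-4H-chromene-4,5,8-trione | COc1ccc(C2=C(OC)C(=O)C3=C(O2)C(=O)C(OC)=CC3=O)c(OC)c1OC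
F6 | step 6 | 2-bromo-6-hydroxy-4-methoxybenzaldehyde | COc1cc(O)c(C=O)c(Br)c1
F7 | step 6 | 2-(benzyloxy)-6-bromo-4-methoxybenzaldehyde | COc1cc(Br)c(C=O)c(OCc2ccccc2)c1
F8 | step 6 | 3-[2-(benzyloxy)-6-bromo-4-methoxyphenyl]-3-hydroxy-2-methoxy-1-(2,3,4-trimethoxyphenyl)propan-1-one, racemic mixture of syn and anti diastereomers | COc1cc(Br)c(C(O)C(OC)C(=O)c2ccc(OC)c(OC)c2OC)c(OCc2ccccc2)c1
F9 | step 6 | 1-[2-(benzyloxy)-6-bromo-4-methoxyphenyl]-2-methoxy-3-(2,3,4-trimethoxyphenyl)propane-1,3-dione, racemic | COc1cc(Br)c(C(=O)C(OC)C(=O)c2ccc(OC)c(OC)c2OC)c(OCc2ccccc2)c1
F10 | step 6 | 5-(benzyloxy)-3,7-dimethoxy-2-(2,3,4-trimethoxyphenyl)-4H-chromen-4-one | COc1cc(OCc2ccccc2)c2c(=O)c(OC)c(-c3ccc(OC)c(OC)c3OC)oc2c1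
F11 | step 3 | 2-bromo-4,6-dimethoxybenzoic acid | COc1cc(Br)c(C(=O)O)c(OC)c1
F12 | step 3 | 2-bromo-4,6-dimethoxybenzoyl chloride | COc1cc(Br)c(C(Cl)=O)c(OC)c1
A1 | alternative 1 | (Z)-1-(2-hydroxy-4,6-dimethoxyphenyl)-2-methoxy-3-(2,3,4-trimethoxyphenyl)prop-2-en-1-one | CO/C(C(=O)c1c(O)cc(OC)cc1OC)=C\c1ccc(OC)c(OC)c1OC
A2 | alternative 1 | (Z)-2-methoxy-3-(2,3,4-trimethoxyphenyl)acrylic acid | CO/C(C(=O)O)=C\c1ccc(OC)c(OC)c1OC
A3 | alternative 1 | 3,5-dimethoxybenzyne (1,2-didehydro-3,5-dimethoxybenzene) | COC1=CC(OC)=CC#C1
A4 | alternative 1 | 3,5-dimethoxy-2-(trimethylsilyl)phenyl trifluoromethanesulfonate | COc1cc(OC)c([Si](C)(C)C)c(OS(=O)(=O)C(F)(F)F)c1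
A5 | alternative 2 | 8-(benzyloxy)-5-hydroxy-3,7-dimethoxy-2-(2,3,4-trimethoxyphenyl)-4H-chromen-4-one | COc1ccc(-c2oc3c(OCc4ccccc4)c(OC)cc(O)c3c(=O)c2OC)c(OC)c1OC
A6 | alternative 2 | 3-methoxy-5-(phenylsulfinyl)-2-(2,3,4-trimethoxyphenyl)-4H-pyran-4-one, racemic at sulfur | COc1ccc(-c2occ(S(=O)c3ccccc3)c(=O)c2OC)c(OC)c1OC
A7 | alternative 2 | [4-(benzyloxy)-1,3-dimethoxybuta-1,3-dien-1-yl]oxy(trimethyl)silane, double-bond geometry not fixed | COC(O[Si](C)(C)C)=CC(OC)=COCc1ccccc1
A8 | alternative 3 | 1-[2,4-dimethoxy-6-(methoxymethoxy)phenyl]-2-methoxy-3-(2,3,4-trimethoxyphenyl)propane-1,3-dione, racemic | COCOc1cc(OC)cc(OC)c1C(=O)C(OC)C(=O)c1ccc(OC)c(OC)c1OC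
A9 | alternative 3 | 2-iodo-1,5-dimethoxy-3-(methoxymethoxy)benzene | COCOc1cc(OC)cc(OC)c1I
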